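## Retrosynthetic overview
1. Target 12 ⇒ cross-metathesis of the 9-(but-1-enyl)decalin 10 with methyl vinyl ketone. This is the only operation after the rings exist.
2. 10 ⇒ acyclic triene 7. One hydrogen-atom-initiated radical cascade forms C4–C5 (ring A first) and then C9–C10 (ring B), and ends by opening of a vinylcyclopropane.
3. 7 already carries all three oxygenated stereocentres (C6, C7, C8), so they steer C5, C10 and C9 and no late oxidation is needed.
4. 7 ⇒ cis-hydrogenation of the alkyne, retentive palladium/AcOH opening of a vinyl epoxide, and chelate-controlled cyclopropylacetylide addition to epoxy ketone 2.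
5. 2 ⇒ catalytic asymmetric nucleophilic epoxidation of pseudoionone 1.

Assumption: positions use labdane numbering (ring A = C1–C5 and C10, ring B = C5–C10, side chain C11, C12, C13, C16); technical pseudoionone is taken as its (3E,5E) isomer (the 5Z isomer converges in step 5, where C10 becomes planar); the (R)-BINOL–lanthanum catalyst is taken to give the (αS,βR) epoxide, as it does with simple trans-enones.

## Route

**Step 1**
Reactants: 1 (3E,5E)-pseudoionone
Product: 2 (3S,4R,5E)-3,4-epoxy-6,10-dimethylundeca-5,9-dien-2-one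
Conditions: La(O-i-Pr)3 (5 mol %), (R)-BINOL (5 mol %), Ph3As=O (5 mol %), TBHP (1.2 equiv, decane), 4 Å MS, THF, rt
Reagents that add atoms: tert-butyl hydroperoxide, CC(C)(C)OO
Why: In this asymmetric Weitz–Scheffer epoxidation the lanthanum peroxide adds only to the electron-poor α,β-alkene (the δ-carbon is fully substituted and the other alkenes are electron-rich), and the BINOL complex sets C6 and C7 as the trans epoxide.

**Step 2**
Reactants: 2 (3S,4R,5E)-3,4-epoxy-6,10-dimethylundeca-5,9-dien-2-one; 3 cyclopropylacetylene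
Product: 5 (2S)-4-cyclopropyl-2-{(2S,3R)-3-[(1E)-2,6-dimethylhepta-1,5-dien-1-yl]oxiran-2-yl}but-3-yn-2-ol, via cyclopropylethynylmagnesium bromide 4 (not isolated)
Conditions: 3, EtMgBr, THF, 0 °C to rt; then 2, THF/CH2Cl2, −78 °C; aq NH4Cl
Reagents that add atoms: cyclopropylacetylene (3), C#CC1CC1
Why: In this Cram-chelate 1,2-addition magnesium bridges the ketone and epoxide oxygens, so the acetylide attacks from the side of H-7 and sets C8 with its oxygen syn to the C7 oxygen, while the epoxide survives at −78 °C.

**Step 3**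
Reactants: 5 (2S)-4-cyclopropyl-2-{(2S,3R)-3-[(1E)-2,6-dimethylhepta-1,5-dien-1-yl]oxiran-2-yl}but-3-yn-2-ol
Product: 6 (3S,4S,5R,6E)-1-cyclopropyl-3,4-dihydroxy-3,7,11-trimethyldodeca-6,10-dien-1-yn-5-yl acetate
Conditions: Pd(PPh3)4 (5 mol %), AcOH (2 equiv), THF, 0 °C, stopped at full conversion
Reagents that add atoms: acetic acid, CC(=O)O
Why: In this Tsuji–Trost-type vinyl epoxide opening zerovalent palladium ionises C6–O with inversion and acetate attacks anti to palladium at the less substituted terminus C6 (C10 is fully substituted), so C6 is retained by double inversion, C7 is untouched, and the 6-OAc/7-OH pattern arises without protecting groups.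

**Step 4**
Reactants: 6 (3S,4S,5R,6E)-1-cyclopropyl-3,4-dihydroxy-3,7,11-trimethyldodeca-6,10-dien-1-yn-5-yl acetate
Product: 7 (1Z,3S,4S,5R,6E)-1-cyclopropyl-3,4-dihydroxy-3,7,11-trimethyldodeca-1,6,10-trien-5-yl acetate
Conditions: H2 (1 atm), Pd/CaCO3 poisoned with Pb(OAc)2 (Lindlar catalyst), quinoline, EtOAc, rt
Reagents that add atoms: none
Why: Lindlar syn-semihydrogenation reduces only the alkyne (the trisubstituted alkenes, allylic acetate and cyclopropane are inert), and the alkene geometry is erased in step 5.

**Step 5 (key step)**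
Reactants: 7 (1Z,3S,4S,5R,6E)-1-cyclopropyl-3,4-dihydroxy-3,7,11-trimethyldodeca-1,6,10-trien-5-yl acetate
Product: 10 (1R,2S,3S,4R,4aS,8aS)-4-[(1E)-but-1-en-1-yl]-2,3-dihydroxy-3,4a,8,8-tetramethyldecahydronaphthalen-1-yl acetate, via monocyclic tertiary radical 8 (not isolated), via bicyclic cyclopropylcarbinyl radical 9 (not isolated)
Conditions: Fe(acac)3 (2.2 equiv), PhSiH3 (4 equiv), degassed EtOH (0.01 M), 60 °C
Reagents that add atoms: none
Why: Proposed new method: the iron hydride formed from Fe(acac)3 and PhSiH3 transfers a hydrogen atom (MHAT) to the terminal trisubstituted alkene (the inner alkene is shielded and deactivated by its allylic acetate, and the cis-disubstituted one would give only a secondary radical); the tertiary C4 radical closes ring A 6-endo at C5 (5-exo would join two quaternary carbons) on the face anti to the bulky C7 branch in the A1,3-minimised rotamer, which sets C5; the planar C10 radical 8 closes ring B 6-exo at C9 through a chair with 6-OAc, 7-OH, 8-OH and the alkenyl arm all equatorial, which sets C10 and C9 as the trans-decalin; radical 9 is then drained irreversibly by cyclopropylcarbinyl opening (about 10^8 s^-1) and a final hydrogen-atom transfer; the closest known chemistry is the iron- or cobalt-hydride-initiated radical bicyclisation of oxygenated polyenes and the Cp2TiCl epoxypolyene cyclisation, and what is new is the unactivated 6-exo terminus with radical-clock termination.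

**Step 6**
Reactants: 10 (1R,2S,3S,4R,4aS,8aS)-4-[(1E)-but-1-en-1-yl]-2,3-dihydroxy-3,4a,8,8-tetramethyldecahydronaphthalen-1-yl acetate; 11 methyl vinyl ketone
Product: 12 (1R,2S,3S,4R,4aS,8aS)-2,3-dihydroxy-3,4a,8,8-tetramethyl-4-[(1E)-3-oxobut-1-en-1-yl]decahydronaphthalen-1-yl acetate (target)
Conditions: 11 (5 equiv), second-generation Hoveyda–Grubbs catalyst [RuCl2(H2IMes)(=CH-C6H4-2-O-i-Pr)] (10 mol %), CH2Cl2, 40 °C
Reagents that add atoms: methyl vinyl ketone (11), C=CC(C)=O
Why: In this olefin cross-metathesis 10 has a single alkene and the electron-poor partner barely homodimerises, the E-enone forms under thermodynamic control (any Z-butenyl isomer of 10 converges), and no stereocentre, alcohol or acetate is touched.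

## Compound list
1 | (3E,5E)-pseudoionone, (3E,5E)-6,10-dimethylundeca-3,5,9-trien-2-one | CC(=O)/C=C/C=C(\C)CCC=C(C)C | starting material
2 | (3S,4R,5E)-3,4-epoxy-6,10-dimethylundeca-5,9-dien-2-one | CC(=O)[C@H]1O[C@@H]1/C=C(\C)CCC=C(C)C | intermediate
3 | cyclopropylacetylene | C#CC1CC1 | starting material
4 | cyclopropylethynylmagnesium bromide (not isolated) | Br[Mg]C#CC1CC1 | intermediate
5 | (2S)-4-cyclopropyl-2-{(2S,3R)-3-[(1E)-2,6-dimethylhepta-1,5-dien-1-yl]oxiran-2-yl}but-3-yn-2-ol | C1CC1C#C[C@](C)(O)[C@H]2O[C@@H]2/C=C(\C)CCC=C(C)C | intermediate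
6 | (3S,4S,5R,6E)-1-cyclopropyl-3,4-dihydroxy-3,7,11-trimethyldodeca-6,10-dien-1-yn-5-yl acetate | C1CC1C#C[C@](C)(O)[C@@H](O)[C@H](OC(C)=O)/C=C(\C)CCC=C(C)C | intermediate
7 | (1Z,3S,4S,5R,6E)-1-cyclopropyl-3,4-dihydroxy-3,7,11-trimethyldodeca-1,6,10-trien-5-yl acetate | C1CC1/C=C\[C@](C)(O)[C@@H](O)[C@H](OC(C)=O)/C=C(\C)CCC=C(C)C | intermediate
8 | monocyclic tertiary radical (ring A closed, C5 set, radical at C10; not isolated) | C1CC1/C=C\[C@](C)(O)[C@@H](O)[C@H](OC(C)=O)[C@H]2C(C)(C)CCC[C]2C | intermediate
9 | bicyclic cyclopropylcarbinyl radical (rings A and B closed, radical at C11; not isolated) | C1CC1[CH][C@H]2[C@](C)(O)[C@@H](O)[C@H](OC(C)=O)[C@H]3C(C)(C)CCC[C@@]32C | intermediate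
10 | (1R,2S,3S,4R,4aS,8aS)-4-[(1E)-but-1-en-1-yl]-2,3-dihydroxy-3,4a,8,8-tetramethyldecahydronaphthalen-1-yl acetate | CC/C=C/[C@H]1[C@](C)(O)[C@@H](O)[C@H](OC(C)=O)[C@H]2C(C)(C)CCC[C@@]21C | intermediate
11 | methyl vinyl ketone | C=CC(C)=O | starting material
12 | 6α-acetoxy-7β,8α-dihydroxy-14,15-dinorlabd-11E-en-13-one (CNP0136046.1) | CC(=O)/C=C/[C@H]1[C@](C)(O)[C@@H](O)[C@H](OC(C)=O)[C@H]2C(C)(C)CCC[C@@]21C | target

Total steps: 6. Longest linear sequence: 6 (1 → 12).

## Steps most likely to fail, with fallbacks

**Step 5.** The risks are premature reduction of the C4 or C10 radical, hydrogen-atom transfer to the vinylcyclopropane, and a slow 6-exo closure. The fallback sets out from 7 and returns at 10, and it starts the same cascade from an epoxide instead of by hydrogen-atom transfer. One equivalent of mCPBA (CH2Cl2, −20 °C) epoxidises the most electron-rich terminal alkene to the terminal epoxide F1, as both C3 epimers. Cp2TiCl (from Cp2TiCl2 and Mn dust, THF, excess), a trivalent titanium reagent, opens F1 to the 3-titanoxy C4 radical. That radical runs the same 6-endo, 6-exo and ring-opening sequence. The primary radical is captured by a second Cp2TiCl and protonated, giving the 3-hydroxy decalin F2. The least hindered 3-OH is converted with thiocarbonyldiimidazole into the imidazolyl thiocarbonate F3. Bu3SnH/AIBN (Barton–McCombie) then removes it to give 10.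

**Step 3.** The risks are 1,4-attack, erosion of configuration at C6, diene formation, and palladium hydride chemistry at the alkyne. The fallback sets out from 5 and returns at 6. Pd2(dba)3 and P(O-i-Pr)3 under CO2 (1 atm, THF) let the C7 alkoxide pick up CO2 and deliver it intramolecularly. The five-membered ring enforces both 1,2-attack and retention, giving the cyclic carbonate F4. LiOH (THF/H2O) then gives the triol F5. The least hindered, allylic 6-OH is acetylated selectively (Ac2O 1 equiv, 2,4,6-collidine, CH2Cl2, −20 °C) to give 6.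

**Step 6.** The risk is that the alkene sits on a carbon flanked by two fully substituted centres. The fallback sets out from 10 and returns at 12, and it keeps all four side-chain carbons instead of exchanging them. Allylic C–H oxidation with catalytic SeO2 and TBHP (CH2Cl2) attacks the unhindered C13 methylene to give the allylic alcohol F6, as both C13 epimers. MnO2 (CH2Cl2) then oxidises only this allylic alcohol to the enone 12.

## Further compounds
F1 | step 5 | (1Z,3S,4S,5R,6E)-1-cyclopropyl-10,11-epoxy-3,4-dihydroxy-3,7,11-trimethyldodeca-1,6-dien-5-yl acetate (both epoxide epimers) | C1CC1/C=C\[C@](C)(O)[C@@H](O)[C@H](OC(C)=O)/C=C(\C)CCC2OC2(C)C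
F2 | step 5 | 3-hydroxy derivative of 10 (labdane C3, both epimers) | CC/C=C/[C@H]1[C@](C)(O)[C@@H](O)[C@H](OC(C)=O)[C@H]2C(C)(C)C(O)CC[C@@]21C
F3 | step 5 | 3-O-(imidazol-1-ylthiocarbonyl) derivative of F2 | CC/C=C/[C@H]1[C@](C)(O)[C@@H](O)[C@H](OC(C)=O)[C@H]2C(C)(C)C(OC(=S)n3ccnc3)CC[C@@]21C
F4 | step 3 | 6,7-cyclic carbonate of the triol corresponding to 6 | C1CC1C#C[C@](C)(O)[C@H]2OC(=O)O[C@@H]2/C=C(\C)CCC=C(C)C
F5 | step 3 | (3S,4S,5R,6E)-1-cyclopropyl-3,7,11-trimethyldodeca-6,10-dien-1-yne-3,4,5-triol | C1CC1C#C[C@](C)(O)[C@@H](O)[C@H](O)/C=C(\C)CCC=C(C)C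
F6 | step 6 | 13-hydroxy analogue of 12 (allylic alcohol, both C13 epimers) | CC(O)/C=C/[C@H]1[C@](C)(O)[C@@H](O)[C@H](OC(C)=O)[C@H]2C(C)(C)CCC[C@@]21C
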